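**Retrosynthetic overview**

1. Target 16 comes from the trans bis-benzyl ether 15 by hydrogenolysis, and 15 from the C3-epimer pair 14 by base equilibration at C3.
2. 14 is opened at O1–C2 and C5 is raised to a formyl group, giving the stereorandom aldehyde ester 12. In the forward direction an enzymatic dynamic reduction sets C4 and the lactone, the only ring formed in the route, closes in the same flask.
3. 12 comes from vinyl ester 10 by C=C cleavage, 10 from acid 9, and 9 from allylic ester 6 by a racemic Ireland–Claisen rearrangement that forms the C3–C4 bond.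
4. 6 comes from acid 5 and allylic alcohol 4, and 4 from benzylated allylcatechol 2 and butenediol 3 by cross-metathesis.
5. Feature: in the lactone O1–C2(=O)–C3–C4–C5, C5 can be carried as a formyl carbon so that C4 is its enolisable α-carbon, while C3 is α to the C2 carbonyl. Both ring stereocentres are therefore base-labile at some stage and can be set after the skeleton is complete.

Key step: step 7

Assumption: the ketoreductase is taken from a commercial screening panel and chosen for (R)-preference at the aldehyde α-carbon; no particular enzyme variant is implied. The olefin geometry of 4 and 6 has no consequence, because the Claisen step is run without stereocontrol.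

**Step 1**
Reactants: 1 4-allylbenzene-1,2-diol
Product: 2 4-allyl-1,2-bis(benzyloxy)benzene
Conditions: BnBr (2.3 equiv), K2CO3, DMF, 60 °C
Reagents that add atoms: benzyl bromide, BrCc1ccccc1
Why: Williamson ether synthesis, in which both catechol phenoxides displace bromide from benzyl bromide (SN2) while the allyl group is inert.

**Step 2**
Reactants: 2 4-allyl-1,2-bis(benzyloxy)benzene; 3 (Z)-but-2-ene-1,4-diol
Product: 4 (E)-4-[3,4-bis(benzyloxy)phenyl]but-2-en-1-ol
Conditions: Hoveyda–Grubbs II (3 mol %), 3 (4 equiv), 1,4-benzoquinone (10 mol %), CH2Cl2, 40 °C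
Reagents that add atoms: none
Why: Olefin cross-metathesis of a terminal allylarene with an excess of the internal cis-diol should give mainly the (E)-allylic alcohol, with benzoquinone suppressing Ru–H migration of the double bond into conjugation with the arene; any (Z) isomer is carried along.

**Step 3**
Reactants: 4 (E)-4-[3,4-bis(benzyloxy)phenyl]but-2-en-1-ol; 5 3-(3,4-dimethoxyphenyl)propanoic acid
Product: 6 (E)-4-[3,4-bis(benzyloxy)phenyl]but-2-en-1-yl 3-(3,4-dimethoxyphenyl)propanoate
Conditions: DCC, DMAP (cat.), CH2Cl2, 0 °C → rt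
Reagents that add atoms: none
Why: Steglich esterification, in which DCC activates the acid and DMAP transfers the acyl group to the unhindered primary allylic alcohol.

**Step 4**
Reactants: 6 (E)-4-[3,4-bis(benzyloxy)phenyl]but-2-en-1-yl 3-(3,4-dimethoxyphenyl)propanoate
Product: 9 3-[3,4-bis(benzyloxy)benzyl]-2-(3,4-dimethoxybenzyl)pent-4-enoic acid (racemic; both diastereomers), via trimethylsilyl ketene acetal 7 (not isolated), via trimethylsilyl ester 8 (not isolated)
Conditions: LDA, TMSCl, THF, −78 °C → 60 °C; then 1 M HCl
Reagents that add atoms: chlorotrimethylsilane, C[Si](C)(C)Cl (its silyl group is present in 7 and 8 only and is lost on work-up)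
Why: Ireland–Claisen rearrangement, in which the O-silylated ester enolate 7 undergoes a [3,3]-sigmatropic shift that forms the later C3–C4 bond and leaves a vinyl group on the later C4; the two new stereocentres are deliberately formed without control, because both are corrected in steps 7 and 8.

**Step 5**
Reactants: 9 3-[3,4-bis(benzyloxy)benzyl]-2-(3,4-dimethoxybenzyl)pent-4-enoic acid
Product: 10 methyl 3-[3,4-bis(benzyloxy)benzyl]-2-(3,4-dimethoxybenzyl)pent-4-enoate (racemic; both diastereomers)
Conditions: MeI, K2CO3, DMF, rt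
Reagents that add atoms: iodomethane, CI
Why: SN2 O-alkylation of the carboxylate by iodomethane, with no other acidic or nucleophilic site in the molecule.

**Step 6**
Reactants: 10 methyl 3-[3,4-bis(benzyloxy)benzyl]-2-(3,4-dimethoxybenzyl)pent-4-enoate
Product: 12 methyl 4-[3,4-bis(benzyloxy)phenyl]-2-(3,4-dimethoxybenzyl)-3-formylbutanoate (all four stereoisomers), via vicinal diol 11 (not isolated)
Conditions: OsO4 (2 mol %), NaIO4 (4 equiv), 2,6-lutidine (2 equiv), dioxane/H2O 3:1, rt; product used crude
Reagents that add atoms: osmium tetroxide, O=[Os](=O)(=O)=O; sodium periodate, [Na+].[O-]I(=O)(=O)=O (re-oxidises osmium and so is the ultimate oxygen source)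
Why: Lemieux–Johnson oxidation, in which OsO4 dihydroxylates the monosubstituted alkene and periodate cleaves diol 11 to the aldehyde and formaldehyde without touching the electron-rich arenes or the benzyl ethers; epimerisation at the aldehyde α-carbon does no harm here.

**Step 7**
Reactants: 12 methyl 4-[3,4-bis(benzyloxy)phenyl]-2-(3,4-dimethoxybenzyl)-3-formylbutanoate (all four stereoisomers)
Product: 14 (4R)-4-[3,4-bis(benzyloxy)benzyl]-3-(3,4-dimethoxybenzyl)dihydrofuran-2(3H)-one (both C3 epimers), via γ-hydroxy ester 13 (not isolated)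
Conditions: ketoreductase, NADP+ (cat.), iPrOH (20% v/v), DMSO (10% v/v), triethanolamine buffer (0.1 M, pH 9), 35 °C; then 1 M HCl to pH 2, EtOAc
Reagents that add atoms: none
Why: In the pH 9 amine buffer the two C4 epimers of each C3 series interconvert through the aldehyde enol(ate), while the ketoreductase binds only the (R)-configured α-branched aldehyde and transfers hydride from NADPH (regenerated from isopropanol by the same enzyme) to the formyl carbon. The closest known reaction type is the alcohol-dehydrogenase dynamic reductive kinetic resolution of racemic α-branched aldehydes (2-arylpropanals to profenols), together with dynamic enzymatic conversions of racemic β-formyl esters whose products cyclise in situ; the α-carbon here carries two alkyl branches and enolises more slowly than an α-aryl one, which is why the higher pH and the tertiary-amine buffer are chosen. The γ-hydroxy ester 13 then closes the only ring by 5-exo-trig acyl substitution of its primary hydroxyl on the methyl ester, which forms the O1–C2 bond, expels methanol and removes the alcohol from the redox equilibrium; the acidic work-up completes the closure. The new stereocentre C4 is set by the enzyme alone, whose pocket must distinguish the benzyl branch from the branched ester-bearing chain, while C3 is not touched and stays as both epimers. The step needs C4 selection that does not depend on the C3 configuration and a racemisation that outruns reduction of the (4S) aldehyde: the first rests on enzyme choice, and the second is helped by the substrate, because the formyl α-hydrogen is far more acidic than the ester α-hydrogen so that only C4 equilibrates, and because the ester is not a ketoreductase substrate.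

**Step 8**
Reactants: 14 (4R)-4-[3,4-bis(benzyloxy)benzyl]-3-(3,4-dimethoxybenzyl)dihydrofuran-2(3H)-one (both C3 epimers)
Product: 15 (3R,4R)-4-[3,4-bis(benzyloxy)benzyl]-3-(3,4-dimethoxybenzyl)dihydrofuran-2(3H)-one
Conditions: DBU (1 equiv), toluene, 80 °C
Reagents that add atoms: none
Why: Base-mediated thermodynamic epimerisation, in which DBU reversibly deprotonates C3 (α to the lactone carbonyl) and reprotonation places the C3 benzyl group trans to the C4 benzyl group, so the (3S,4R) cis epimer should converge on the (3R,4R) trans lactone; C4 has no acidic hydrogen and keeps its configuration.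

**Step 9**
Reactants: 15 (3R,4R)-4-[3,4-bis(benzyloxy)benzyl]-3-(3,4-dimethoxybenzyl)dihydrofuran-2(3H)-one
Product: 16 (3R,4R)-4-(3,4-dihydroxybenzyl)-3-(3,4-dimethoxybenzyl)dihydrofuran-2(3H)-one
Conditions: H2 (1 atm), 10% Pd/C, EtOAc/MeOH, rt; work-up under argon
Reagents that add atoms: none
Why: Catalytic hydrogenolysis of the two aryl benzyl ethers on Pd/C under neutral conditions, which leaves the methyl ethers, the lactone and both stereocentres unchanged.

**Compound list**

1 | 4-allylbenzene-1,2-diol | C=CCc1ccc(O)c(O)c1 | starting material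
2 | 4-allyl-1,2-bis(benzyloxy)benzene | C=CCc1ccc(OCc2ccccc2)c(OCc2ccccc2)c1 | intermediate
3 | (Z)-but-2-ene-1,4-diol | OC/C=C\CO | starting material
4 | (E)-4-[3,4-bis(benzyloxy)phenyl]but-2-en-1-ol | OC/C=C/Cc1ccc(OCc2ccccc2)c(OCc2ccccc2)c1 | intermediate
5 | 3-(3,4-dimethoxyphenyl)propanoic acid | COc1ccc(CCC(=O)O)cc1OC | starting material
6 | (E)-4-[3,4-bis(benzyloxy)phenyl]but-2-en-1-yl 3-(3,4-dimethoxyphenyl)propanoate | COc1ccc(CCC(=O)OC/C=C/Cc2ccc(OCc3ccccc3)c(OCc3ccccc3)c2)cc1OC | intermediate
7 | trimethylsilyl ketene acetal of 6 (ketene acetal geometry not defined) | COc1ccc(CC=C(O[Si](C)(C)C)OC/C=C/Cc2ccc(OCc3ccccc3)c(OCc3ccccc3)c2)cc1OC | intermediate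
8 | trimethylsilyl 3-[3,4-bis(benzyloxy)benzyl]-2-(3,4-dimethoxybenzyl)pent-4-enoate (racemic, both diastereomers) | COc1ccc(CC(C(=O)O[Si](C)(C)C)C(C=C)Cc2ccc(OCc3ccccc3)c(OCc3ccccc3)c2)cc1OC | intermediate
9 | 3-[3,4-bis(benzyloxy)benzyl]-2-(3,4-dimethoxybenzyl)pent-4-enoic acid (racemic, both diastereomers) | COc1ccc(CC(C(=O)O)C(C=C)Cc2ccc(OCc3ccccc3)c(OCc3ccccc3)c2)cc1OC | intermediate
10 | methyl 3-[3,4-bis(benzyloxy)benzyl]-2-(3,4-dimethoxybenzyl)pent-4-enoate (racemic, both diastereomers) | COC(=O)C(Cc1ccc(OC)c(OC)c1)C(C=C)Cc1ccc(OCc2ccccc2)c(OCc2ccccc2)c1 | intermediate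
11 | methyl 3-[3,4-bis(benzyloxy)benzyl]-2-(3,4-dimethoxybenzyl)-4,5-dihydroxypentanoate (stereoisomer mixture) | COC(=O)C(Cc1ccc(OC)c(OC)c1)C(C(O)CO)Cc1ccc(OCc2ccccc2)c(OCc2ccccc2)c1 | intermediate
12 | methyl 4-[3,4-bis(benzyloxy)phenyl]-2-(3,4-dimethoxybenzyl)-3-formylbutanoate (all four stereoisomers) | COC(=O)C(Cc1ccc(OC)c(OC)c1)C(C=O)Cc1ccc(OCc2ccccc2)c(OCc2ccccc2)c1 | intermediate
13 | methyl (3R)-4-[3,4-bis(benzyloxy)phenyl]-2-(3,4-dimethoxybenzyl)-3-(hydroxymethyl)butanoate (both C2 epimers) | COC(=O)C(Cc1ccc(OC)c(OC)c1)[C@H](CO)Cc1ccc(OCc2ccccc2)c(OCc2ccccc2)c1 | intermediate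
14 | (4R)-4-[3,4-bis(benzyloxy)benzyl]-3-(3,4-dimethoxybenzyl)dihydrofuran-2(3H)-one (both C3 epimers) | COc1ccc(CC2C(=O)OC[C@@H]2Cc2ccc(OCc3ccccc3)c(OCc3ccccc3)c2)cc1OC | intermediate
15 | (3R,4R)-4-[3,4-bis(benzyloxy)benzyl]-3-(3,4-dimethoxybenzyl)dihydrofuran-2(3H)-one | COc1ccc(C[C@H]2C(=O)OC[C@@H]2Cc2ccc(OCc3ccccc3)c(OCc3ccccc3)c2)cc1OC | intermediate
16 | (3R,4R)-4-(3,4-dihydroxybenzyl)-3-(3,4-dimethoxybenzyl)dihydrofuran-2(3H)-one | COc1ccc(C[C@H]2C(=O)OC[C@@H]2Cc2ccc(O)c(O)c2)cc1OC | target

**Totals**

Total step count: 9. Longest linear sequence: 9 steps (1 → 16); 3 and 5 are commercial and enter in steps 2 and 3.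

**Steps most likely to fail**

Step 7. Enolisation at the dialkyl-substituted C4 may be too slow relative to hydride transfer to the unwanted epimer, so the resolution would stop being dynamic and either stall near half conversion or lose enantiopurity. The enzyme may also accept only one C3 series, or take up the very lipophilic substrate poorly. The fallback sets out from 12 and returns at 15. Chemoselective reduction of the aldehyde with NaBH4 in MeOH at 0 °C gives the stereorandom methyl 4-[3,4-bis(benzyloxy)phenyl]-2-(3,4-dimethoxybenzyl)-3-(hydroxymethyl)butanoate F1. Catalytic TsOH in CH2Cl2 closes it to the stereorandom lactone 4-[3,4-bis(benzyloxy)benzyl]-3-(3,4-dimethoxybenzyl)dihydrofuran-2(3H)-one F2. DBU in toluene, as in step 8, should turn F2 into the racemic trans lactone, that is 15 together with its enantiomer (3S,4S)-4-[3,4-bis(benzyloxy)benzyl]-3-(3,4-dimethoxybenzyl)dihydrofuran-2(3H)-one F3. Preparative chromatography on a polysaccharide chiral stationary phase then separates 15 from F3.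

Step 2. Ruthenium hydride species may move the allyl double bond into conjugation with the arene, which leads to chain-shortened metathesis products; self-metathesis of 2 and poor mixing of the polar diol with the catalyst may add to the loss. The fallback sets out from 2 and returns at 4. Lemieux–Johnson cleavage of 2 (OsO4 cat., NaIO4, 2,6-lutidine, dioxane/H2O) passes through 3-[3,4-bis(benzyloxy)phenyl]propane-1,2-diol F4 and gives [3,4-bis(benzyloxy)phenyl]acetaldehyde F5. Wittig olefination of F5 with methyl (triphenylphosphoranylidene)acetate in CH2Cl2 under neutral conditions gives methyl (E)-4-[3,4-bis(benzyloxy)phenyl]but-2-enoate F6. DIBAL-H in CH2Cl2 at −78 °C reduces the ester of F6 to the allylic alcohol 4.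

Step 6. The secondary hydroxyl of diol 11 may close onto the methyl ester before periodate cleaves the diol, which would block the cleavage; over-oxidation and loss of the sensitive β-formyl ester on isolation are further risks. The fallback sets out from 10 and returns at 12, and it avoids any free diol. Ozonolysis in CH2Cl2 at −78 °C to the Sudan Red 7B end-point gives the secondary ozonide methyl 4-[3,4-bis(benzyloxy)phenyl]-2-(3,4-dimethoxybenzyl)-3-(1,2,4-trioxolan-3-yl)butanoate F7. Reduction of F7 in the same flask with PPh3 releases 12.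

**Further compounds**

F1 | step 7 | methyl 4-[3,4-bis(benzyloxy)phenyl]-2-(3,4-dimethoxybenzyl)-3-(hydroxymethyl)butanoate, all four stereoisomers | COC(=O)C(Cc1ccc(OC)c(OC)c1)C(CO)Cc1ccc(OCc2ccccc2)c(OCc2ccccc2)c1
F2 | step 7 | 4-[3,4-bis(benzyloxy)benzyl]-3-(3,4-dimethoxybenzyl)dihydrofuran-2(3H)-one, all four stereoisomers | COc1ccc(CC2C(=O)OCC2Cc2ccc(OCc3ccccc3)c(OCc3ccccc3)c2)cc1OC
F3 | step 7 | (3S,4S)-4-[3,4-bis(benzyloxy)benzyl]-3-(3,4-dimethoxybenzyl)dihydrofuran-2(3H)-one | COc1ccc(C[C@@H]2C(=O)OC[C@H]2Cc2ccc(OCc3ccccc3)c(OCc3ccccc3)c2)cc1OC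
F4 | step 2 | 3-[3,4-bis(benzyloxy)phenyl]propane-1,2-diol (racemic) | OCC(O)Cc1ccc(OCc2ccccc2)c(OCc2ccccc2)c1
F5 | step 2 | [3,4-bis(benzyloxy)phenyl]acetaldehyde | O=CCc1ccc(OCc2ccccc2)c(OCc2ccccc2)c1
F6 | step 2 | methyl (E)-4-[3,4-bis(benzyloxy)phenyl]but-2-enoate | COC(=O)/C=C/Cc1ccc(OCc2ccccc2)c(OCc2ccccc2)c1
F7 | step 6 | methyl 4-[3,4-bis(benzyloxy)phenyl]-2-(3,4-dimethoxybenzyl)-3-(1,2,4-trioxolan-3-yl)butanoate (stereoisomer mixture) | COC(=O)C(Cc1ccc(OC)c(OC)c1)C(C1OCOO1)Cc1ccc(OCc2ccccc2)c(OCc2ccccc2)c1
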